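The dihydrofuran ring (ring C: O1, C2, C3, C3a, C7a) is disconnected at C2–C3. C2 is benzylic to ring A and bonded to O1, so its C–H bond is activated towards electrophilic carbenoids, and C3 can carry its CH2OH as an ester. A rhodium carbenoid at C3, generated from an aryl diazoacetate on ring B, therefore inserts into that C–H bond 1,5 to it, closing ring C and fixing C2 under catalyst control; base equilibration then sets C3 trans. The precursor is an open benzyl aryl ether lacking ring C, a 2-(arylmethoxy)aryl diazoacetate assembled from 5-iodovanillin and syringaldehyde; hydride reduction completes the target.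

Key step: step 6

Numbering: benzofuran numbering (O1, C2, C3, C3a, C4 to C7, C7a); ring A is the 4-hydroxy-3,5-dimethoxyphenyl ring on C2, ring B the benzo ring, ring C the dihydrofuran ring.

Assumption: Rh2(S-PTTL)4 is taken to deliver the 2R configuration, as expected for 1,5-insertions of 2-(benzyloxy)aryl diazoacetates with this ligand; should the opposite sense be found, Rh2(R-PTTL)4 would be used with no other change.

Step 1
Reactants: 1 syringaldehyde (4-hydroxy-3,5-dimethoxybenzaldehyde)
Product: 2 4-formyl-2,6-dimethoxyphenyl 2,2-dimethylpropanoate (pivalate of 1)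
Conditions: PivCl, Et3N, DMAP (cat.), CH2Cl2, 0 °C to rt
Reagents that add atoms: pivaloyl chloride, CC(C)(C)C(=O)Cl
Why: DMAP-catalysed O-acylation of the phenol; the pivalate lowers the donor strength of ring A for the carbenoid step, should survive the Pd, Rh and amine-base steps, and is removed by hydride in the last step.

Step 2
Reactants: 2 4-formyl-2,6-dimethoxyphenyl 2,2-dimethylpropanoate
Product: 3 4-(hydroxymethyl)-2,6-dimethoxyphenyl 2,2-dimethylpropanoate
Conditions: NaBH4, THF/MeOH, 0 °C
Reagents that add atoms: none
Why: Chemoselective borohydride reduction of the aryl aldehyde, which should leave the hindered aryl pivalate intact at 0 °C.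

Step 3
Reactants: 4 5-iodovanillin (4-hydroxy-3-iodo-5-methoxybenzaldehyde); 5 methyl (triphenylphosphoranylidene)acetate
Product: 6 methyl (2E)-3-(4-hydroxy-3-iodo-5-methoxyphenyl)prop-2-enoate
Conditions: 5 (2.2 equiv), toluene, 100 °C
Reagents that add atoms: none
Why: Wittig olefination with a stabilised ylide, which should give the E alkene through reversible oxaphosphetane formation; the excess of 5 covers reversible proton transfer from the acidic phenol.

Step 4
Reactants: 6 methyl (2E)-3-(4-hydroxy-3-iodo-5-methoxyphenyl)prop-2-enoate; 3 4-(hydroxymethyl)-2,6-dimethoxyphenyl 2,2-dimethylpropanoate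
Product: 7 methyl (2E)-3-[4-({4-[(2,2-dimethylpropanoyl)oxy]-3,5-dimethoxyphenyl}methoxy)-3-iodo-5-methoxyphenyl]prop-2-enoate
Conditions: PPh3, DIAD, THF, 0 °C to rt
Reagents that add atoms: none
Why: Mitsunobu etherification, in which the acidic iodophenol 6 protonates the betaine and its phenoxide displaces the primary benzylic oxyphosphonium ion of 3, so that no labile benzyl halide is needed and the esters and the aryl iodide stay untouched.

Step 5
Reactants: 7 methyl (2E)-3-[4-({4-[(2,2-dimethylpropanoyl)oxy]-3,5-dimethoxyphenyl}methoxy)-3-iodo-5-methoxyphenyl]prop-2-enoate; 8 ethyl diazoacetate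
Product: 9 ethyl 2-diazo-2-{2-({4-[(2,2-dimethylpropanoyl)oxy]-3,5-dimethoxyphenyl}methoxy)-3-methoxy-5-[(1E)-3-methoxy-3-oxoprop-1-en-1-yl]phenyl}acetate
Conditions: Pd(PPh3)4 (5 mol %), Ag2CO3 (0.5 equiv), Et3N (1.3 equiv), toluene, rt
Reagents that add atoms: none
Why: Palladium-catalysed cross-coupling of an aryl iodide with an acceptor diazo compound with retention of the diazo group: oxidative addition of zerovalent palladium to the C–I bond, silver-assisted iodide abstraction, C-palladation of the amine-deprotonated diazoacetate and reductive elimination should all run at room temperature, where neither Heck reaction of the cinnamate nor loss of N2 should compete.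

Step 6
Reactants: 9 ethyl 2-diazo-2-{2-({4-[(2,2-dimethylpropanoyl)oxy]-3,5-dimethoxyphenyl}methoxy)-3-methoxy-5-[(1E)-3-methoxy-3-oxoprop-1-en-1-yl]phenyl}acetate
Product: 11 ethyl (2R,3R)-2-{4-[(2,2-dimethylpropanoyl)oxy]-3,5-dimethoxyphenyl}-7-methoxy-5-[(1E)-3-methoxy-3-oxoprop-1-en-1-yl]-2,3-dihydro-1-benzofuran-3-carboxylate (2,3-trans diester), via cis-(2R,3S) diester 10 (not isolated)
Conditions: dirhodium tetrakis[N-phthaloyl-(S)-tert-leucinate], Rh2(S-PTTL)4 (2 mol %), toluene, −78 to −40 °C, slow addition of 9; then DBU (1 equiv), warm to 40 °C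
Reagents that add atoms: none
Why: Loss of N2 from 9 at the dirhodium tetracarboxylate should give an electrophilic donor/acceptor carbenoid at the future C3, which inserts through a concerted, asynchronous three-centre transition state into the C–H bond of the O1–CH2–ring A group, forming the C2–C3 bond. The closest known reaction type is the enantioselective intramolecular 1,5-C–H insertion of 2-(benzyloxy)aryl diazoacetates to cis-2-aryl-2,3-dihydrobenzofuran-3-carboxylates under chiral dirhodium carboxylate catalysis. Ring C is the only ring closed, by 1,5-insertion through a five-membered cyclic transition state in which C3 and C2 are tethered by C3a, C7a and O1. C2 is set by the catalyst, which should select one of the two enantiotopic benzylic hydrogens (2R expected with the S ligand), while C3 is first set cis by the insertion geometry and is then equilibrated by DBU through the ester enolate to the more stable 2,3-trans (3R) diester without touching the non-acidic C2. The step needs 1,5-C–H insertion to outrun cyclopropanation, aromatic addition, oxonium ylide formation and carbene dimerisation, and a concerted insertion to outrun stepwise hydride transfer. The substrate secures this by placing the only α-oxy benzylic C–H bond five atoms from the carbenoid, by the C7 methoxy group that twists the benzyloxy group out of the plane of ring B towards the carbenoid, by the electron-poor trans-disubstituted cinnamate, and by the pivalate that lowers the donor strength of ring A.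

Step 7
Reactants: 11 ethyl (2R,3R)-2-{4-[(2,2-dimethylpropanoyl)oxy]-3,5-dimethoxyphenyl}-7-methoxy-5-[(1E)-3-methoxy-3-oxoprop-1-en-1-yl]-2,3-dihydro-1-benzofuran-3-carboxylate
Product: 12 4-[(2R,3S)-3-(hydroxymethyl)-5-[(1E)-3-hydroxyprop-1-en-1-yl]-7-methoxy-2,3-dihydro-1-benzofuran-2-yl]-2,6-dimethoxyphenol (target)
Conditions: i-Bu2AlH (excess), CH2Cl2, −78 to 0 °C; then aq. potassium sodium tartrate
Reagents that add atoms: none
Why: Hydride reduction with i-Bu2AlH should convert both esters into primary alcohols (1,2-reduction of the cinnamate, keeping the E alkene) and cleave the aryl pivalate in the same operation, while C2 and C3 stay untouched because the C3 ester is reduced through tetrahedral aluminium alkoxides and is never enolised (the descriptor at C3 changes from R to S only through the priority change from ester to CH2OH).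

Compound list
1 | syringaldehyde (4-hydroxy-3,5-dimethoxybenzaldehyde) | COc1cc(C=O)cc(OC)c1O | starting material
2 | 4-formyl-2,6-dimethoxyphenyl 2,2-dimethylpropanoate | COc1cc(C=O)cc(OC)c1OC(=O)C(C)(C)C | intermediate
3 | 4-(hydroxymethyl)-2,6-dimethoxyphenyl 2,2-dimethylpropanoate | COc1cc(CO)cc(OC)c1OC(=O)C(C)(C)C | intermediate
4 | 5-iodovanillin (4-hydroxy-3-iodo-5-methoxybenzaldehyde) | COc1cc(C=O)cc(I)c1O | starting material
5 | methyl (triphenylphosphoranylidene)acetate | COC(=O)C=P(c1ccccc1)(c1ccccc1)c1ccccc1 | starting material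
6 | methyl (2E)-3-(4-hydroxy-3-iodo-5-methoxyphenyl)prop-2-enoate | COC(=O)/C=C/c1cc(I)c(O)c(OC)c1 | intermediate
7 | methyl (2E)-3-[4-({4-[(2,2-dimethylpropanoyl)oxy]-3,5-dimethoxyphenyl}methoxy)-3-iodo-5-methoxyphenyl]prop-2-enoate | COC(=O)/C=C/c1cc(I)c(OCc2cc(OC)c(OC(=O)C(C)(C)C)c(OC)c2)c(OC)c1 | intermediate
8 | ethyl diazoacetate | CCOC(=O)C=[N+]=[N-] | starting material
9 | ethyl 2-diazo-2-{2-({4-[(2,2-dimethylpropanoyl)oxy]-3,5-dimethoxyphenyl}methoxy)-3-methoxy-5-[(1E)-3-methoxy-3-oxoprop-1-en-1-yl]phenyl}acetate | CCOC(=O)C(=[N+]=[N-])c1cc(/C=C/C(=O)OC)cc(OC)c1OCc1cc(OC)c(OC(=O)C(C)(C)C)c(OC)c1 | intermediate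
10 | ethyl (2R,3S)-2-{4-[(2,2-dimethylpropanoyl)oxy]-3,5-dimethoxyphenyl}-7-methoxy-5-[(1E)-3-methoxy-3-oxoprop-1-en-1-yl]-2,3-dihydro-1-benzofuran-3-carboxylate (2,3-cis) | COc1cc([C@@H]2Oc3c(OC)cc(/C=C/C(=O)OC)cc3[C@@H]2C(=O)OCC)cc(OC)c1OC(=O)C(C)(C)C | intermediate (not isolated)
11 | ethyl (2R,3R)-2-{4-[(2,2-dimethylpropanoyl)oxy]-3,5-dimethoxyphenyl}-7-methoxy-5-[(1E)-3-methoxy-3-oxoprop-1-en-1-yl]-2,3-dihydro-1-benzofuran-3-carboxylate (2,3-trans) | COc1cc([C@@H]2Oc3c(OC)cc(/C=C/C(=O)OC)cc3[C@H]2C(=O)OCC)cc(OC)c1OC(=O)C(C)(C)C | intermediate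
12 | 4-[(2R,3S)-3-(hydroxymethyl)-5-[(1E)-3-hydroxyprop-1-en-1-yl]-7-methoxy-2,3-dihydro-1-benzofuran-2-yl]-2,6-dimethoxyphenol | COc1cc([C@@H]2Oc3c(OC)cc(/C=C/CO)cc3[C@H]2CO)cc(OC)c1O | target

Total step count: 7. Longest linear sequence: 6 steps (steps 1, 2, 4, 5, 6, 7).

Steps most likely to fail

Step 6. Facial selectivity may be poor if the insertion turns stepwise: hydride transfer from the electron-rich benzylic position would give an oxocarbenium/rhodium enolate pair that closes outside catalyst control. Fallback: it sets out from 9 and gives up asymmetric induction for resolution. Decomposition of 9 with achiral Rh2(OAc)4 (CH2Cl2, rt) followed by DBU should close ring C whichever pathway operates. It would give the cis diester 10 together with its enantiomer, the cis (2S,3R) diester F1, and after equilibration the trans diester 11 together with its enantiomer, the trans (2S,3S) diester F2. Preparative chromatography on a cellulose tris(3,5-dimethylphenylcarbamate) stationary phase would separate 11 from F2, and the route is rejoined at 11.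

Step 5. Oxidative addition and C-palladation at the doubly ortho-substituted iodide may be slow, leaving time for palladium-carbene decomposition of ethyl diazoacetate and for dipolar cycloaddition of the diazo compound to the cinnamate. Fallback: it sets out from 7 and makes the C–C bond before the diazo group. Negishi-type coupling of 7 with the Reformatsky reagent BrZnCH2CO2Et (from ethyl bromoacetate and zinc dust; Pd2(dba)3, XPhos, THF, rt to 50 °C) should give ethyl 2-{2-({4-[(2,2-dimethylpropanoyl)oxy]-3,5-dimethoxyphenyl}methoxy)-3-methoxy-5-[(1E)-3-methoxy-3-oxoprop-1-en-1-yl]phenyl}acetate F3. Regitz diazo transfer to its benzylic methylene (4-acetamidobenzenesulfonyl azide, DBU, MeCN, 0 °C to rt) then returns to the route at 9.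

Step 4. The electron-rich benzylic oxyphosphonium ion may be captured by the hydrazide anion instead of the hindered, weakly nucleophilic phenoxide, or the displacement may stall. Fallback: it sets out from 3 and replaces redox condensation by a Williamson etherification. PBr3 (CH2Cl2, 0 °C) should convert 3 into 4-(bromomethyl)-2,6-dimethoxyphenyl 2,2-dimethylpropanoate F4, which the pivalate keeps from ionising. Alkylation of phenol 6 with F4 (K2CO3, DMF, rt) returns to the route at 7.

Further compounds
F1 | step 6 | ethyl (2S,3R)-2-{4-[(2,2-dimethylpropanoyl)oxy]-3,5-dimethoxyphenyl}-7-methoxy-5-[(1E)-3-methoxy-3-oxoprop-1-en-1-yl]-2,3-dihydro-1-benzofuran-3-carboxylate (enantiomer of 10) | COc1cc([C@H]2Oc3c(OC)cc(/C=C/C(=O)OC)cc3[C@H]2C(=O)OCC)cc(OC)c1OC(=O)C(C)(C)C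
F2 | step 6 | ethyl (2S,3S)-2-{4-[(2,2-dimethylpropanoyl)oxy]-3,5-dimethoxyphenyl}-7-methoxy-5-[(1E)-3-methoxy-3-oxoprop-1-en-1-yl]-2,3-dihydro-1-benzofuran-3-carboxylate (enantiomer of 11) | COc1cc([C@H]2Oc3c(OC)cc(/C=C/C(=O)OC)cc3[C@@H]2C(=O)OCC)cc(OC)c1OC(=O)C(C)(C)C
F3 | step 5 | ethyl 2-{2-({4-[(2,2-dimethylpropanoyl)oxy]-3,5-dimethoxyphenyl}methoxy)-3-methoxy-5-[(1E)-3-methoxy-3-oxoprop-1-en-1-yl]phenyl}acetate | CCOC(=O)Cc1cc(/C=C/C(=O)OC)cc(OC)c1OCc1cc(OC)c(OC(=O)C(C)(C)C)c(OC)c1
F4 | step 4 | 4-(bromomethyl)-2,6-dimethoxyphenyl 2,2-dimethylpropanoate | COc1cc(CBr)cc(OC)c1OC(=O)C(C)(C)C
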